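**Retrosynthetic overview**
1. The C3 arm is adjusted last. The methyl ester comes from the acid, and the acid from a primary alcohol, so the arm is carried as CH2CH2OH.
2. Key disconnection: the exocyclic bond between C5 of the 1,2-dioxolane and the first CH2 of the C15 trienyl chain. The partners are a bis(trienyl)zinc and (1S,5S)-1,5-dimethyl-2,6,7-trioxabicyclo[3.2.1]octane, which is opened with TMSOTf.
3. Enabling feature: C5 is bonded to ring oxygen O1 of the O1–O2 peroxide, so it is a latent peroxycarbenium carbon. The two-carbon arm on C3 lies 1,3 across the five-membered ring, so its terminal oxygen can be tied to C5 as a six-membered oxane ring that serves as leaving group and face shield.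
4. Ring order: temporary 1,3-dioxolane ketal, then oxirane, then oxetane (catalytic asymmetric double methylene transfer to mono-protected acetylacetone). The 1,2-dioxolane and the oxane then form together (invertive perhydrolysis and transketalisation), and the oxane is opened again in the key step.
5. Chain: (Z)-hex-3-en-1-ol (Takai iodo-olefination) plus 8-chlorooct-1-yne (hydrozirconation and palladium-catalysed coupling), then Cl to I to Zn.

Key step: step 10

Assumption: the (S)-binaphthoxide lanthanum–lithium complex is taken to give the (S)-epoxide, with methyl as the small ketone substituent; if the sense of induction is the opposite, the (R)-binaphthoxide complex is used and nothing else changes.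

**Route**

Step 1
Reactants: 1 pentane-2,4-dione (acetylacetone)
Product: 2 1-(2-methyl-1,3-dioxolan-2-yl)propan-2-one
Conditions: ethylene glycol (1.0 equiv), p-TsOH·H2O (cat.), toluene, reflux, Dean–Stark
Reagents that add atoms: ethylene glycol, OCCO
Why: Acid-catalysed ketalisation with one equivalent of diol under water removal masks one of the two equivalent carbonyl groups of the symmetric diketone, and the mono-ketal is separated from diketone and bis-ketal by distillation.

Step 2
Reactants: 2 1-(2-methyl-1,3-dioxolan-2-yl)propan-2-one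
Product: 4 2-methyl-2-{[(2R)-2-methyloxetan-2-yl]methyl}-1,3-dioxolane, via (S)-epoxide 3 (not isolated)
Conditions: Me2S(O)=CH2 (from Me3S(O)Cl + NaH, THF, reflux, filtered; 1.2 equiv), LaLi3[(S)-binaphthoxide]3 (5 mol %), (2,4,6-(MeO)3C6H2)3P=O (5 mol %), 5 Å MS, THF, rt; then more ylide (1.2 equiv) and LaLi3[(S)-binaphthoxide]3 (15 mol %), 45 °C
Reagents that add atoms: dimethylsulfoxonium methylide (two CH2 units), C[S+](C)(=O)[CH2-]
Why: This is a catalytic asymmetric Corey–Chaykovsky epoxidation of an alkyl methyl ketone followed in the same flask by sulfoxonium-ylide ring expansion of the 2,2-disubstituted epoxide, in which the chiral lanthanum–lithium binaphthoxide binds ketone and ylide together and tells methyl from the branched CH2 group (setting the tertiary C–O stereocentre) and the second methylene attacks only the CH2 terminus of the epoxide, so that this C–O bond and its configuration are kept.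

Step 3
Reactants: 4 2-methyl-2-{[(2R)-2-methyloxetan-2-yl]methyl}-1,3-dioxolane
Product: 6 (1S,5S)-1,5-dimethyl-2,6,7-trioxabicyclo[3.2.1]octane, via (S)-hydroperoxy alcohol 5 (not isolated)
Conditions: anhydrous H2O2 in Et2O (10 equiv), TMSOTf (0.2 equiv), Et2O, −78 to 0 °C; aq NaHCO3 wash; then p-TsOH·H2O (5 mol %), 4 Å MS, CH2Cl2, rt
Reagents that add atoms: hydrogen peroxide, OO
Why: Lewis-acid-mediated perhydrolysis of a 2,2-dialkyl oxetane takes place at the tertiary carbon in a borderline SN2 manner with inversion, which sets the future C3 stereocentre as a C–OO bond, and the new hydroperoxide and primary alcohol then displace the glycol from the neighbouring ketal (transketalisation under thermodynamic control, closing the five-membered peroxide ring and the six-membered oxane ring on the same carbon), with the bridgehead ketal centre dictated by the geometry of the bicycle.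

Step 4
Reactants: 7 1-bromo-6-chlorohexane
Product: 8 8-chlorooct-1-yne
Conditions: LiC≡CH·H2NCH2CH2NH2 (1.1 equiv), DMSO, 0 °C to rt
Reagents that add atoms: lithium acetylide–ethylenediamine complex, [Li+].[C-]#C.NCCN
Why: SN2 alkylation of lithium acetylide at the more reactive C–Br end of the dihalide leaves the chloride untouched.

Step 5
Reactants: 9 (Z)-hex-3-en-1-ol
Product: 10 (Z)-hex-3-enal
Conditions: Dess–Martin periodinane (1.1 equiv), CH2Cl2, 0 °C; short silica plug, used at once
Reagents that add atoms: none
Why: Dess–Martin oxidation is neutral and fast enough to give the β,γ-unsaturated aldehyde before the Z-alkene can move into conjugation.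

Step 6
Reactants: 10 (Z)-hex-3-enal
Product: 11 (1E,4Z)-1-iodohepta-1,4-diene
Conditions: CrCl2 (6 equiv), CHI3 (2 equiv), THF/dioxane, 0 °C
Reagents that add atoms: iodoform, IC(I)I
Why: Takai olefination with the geminal dichromium reagent from CHI3 converts the aldehyde into the (E)-alkenyl iodide under non-basic conditions, so the skipped Z-alkene is neither isomerised nor conjugated.

Step 7
Reactants: 8 8-chlorooct-1-yne; 11 (1E,4Z)-1-iodohepta-1,4-diene
Product: 13 (3Z,6E,8E)-15-chloropentadeca-3,6,8-triene, via alkenylzirconocene chloride 12 (not isolated)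
Conditions: 8, Cp2Zr(H)Cl (1.1 equiv), THF, rt; then 11, Pd(PPh3)4 (5 mol %), THF, rt
Reagents that add atoms: Cp2Zr(H)Cl, [H][Zr](Cl)(C1C=CC=C1)C1C=CC=C1 (its metal fragment stays only in 12; only its hydride ends in 13)
Why: Syn hydrozirconation of the terminal alkyne places zirconium on the terminal carbon with E geometry, and the Negishi-type palladium-catalysed alkenyl–alkenyl coupling proceeds with retention at both partners, which fixes the E,E-diene while the alkyl chloride and the Z-alkene are spectators.

Step 8
Reactants: 13 (3Z,6E,8E)-15-chloropentadeca-3,6,8-triene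
Product: 14 (3Z,6E,8E)-15-iodopentadeca-3,6,8-triene
Conditions: NaI (5 equiv), acetone, reflux, dark
Reagents that add atoms: sodium iodide, [Na+].[I-]
Why: Finkelstein halide exchange at the primary carbon is driven by precipitation of NaCl.

Step 9
Reactants: 14 (3Z,6E,8E)-15-iodopentadeca-3,6,8-triene
Product: 15 bis[(7E,9E,12Z)-pentadeca-7,9,12-trien-1-yl]zinc
Conditions: Et2Zn (neat, 1.5 equiv), CuI (0.3 mol %), 50 °C; volatiles removed at 0.1 mmHg; residue taken up in CH2Cl2 and used directly
Reagents that add atoms: diethylzinc, CC[Zn]CC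
Why: Copper-catalysed iodine–zinc exchange of a primary alkyl iodide with Et2Zn, driven by removal of volatile EtI and excess Et2Zn, gives a salt-free and ether-free dialkylzinc, which matters because salts and donor solvents would quench the Lewis acid of the next step.

Step 10
Reactants: 6 (1S,5S)-1,5-dimethyl-2,6,7-trioxabicyclo[3.2.1]octane; 15 bis[(7E,9E,12Z)-pentadeca-7,9,12-trien-1-yl]zinc
Product: 18 2-[(3S,5S)-3,5-dimethyl-5-[(7E,9E,12Z)-pentadeca-7,9,12-trien-1-yl]-1,2-dioxolan-3-yl]ethan-1-ol, via peroxycarbenium triflate 16 (not isolated), via trimethylsilyl ether 17 (not isolated)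
Conditions: 6 (1.0 equiv), 15 (1.2 equiv), CH2Cl2, −78 °C; TMSOTf (1.1 equiv) added last and slowly, −78 to −40 °C; then aq citric acid/MeOH, 0 °C
Reagents that add atoms: TMSOTf, C[Si](C)(C)OS(=O)(=O)C(F)(F)F (its atoms stay only in 16 and 17 and are lost on work-up)
Why: Proposed new method: TMSOTf silylates the most basic oxygen of 6, the bridging ether oxygen O2, and the C1–O2 bond ionises with lone-pair help from the neighbouring peroxide oxygen to the tethered peroxycarbenium ion 16, which stays in equilibrium with the silyloxonium form of 6 until a primary alkyl group passes from zinc in 15 to the cationic carbon to give 17, whose silyl ether is cleaved on acidic work-up. The closest known reaction types are the Lewis-acid-mediated displacement of 3-alkoxy-1,2-dioxolanes by allylsilanes, silyl enol ethers and silyl ketene acetals through the same kind of cation, and the SN1-type alkylation of ketals, acyloxy-assisted glycosyl donors and tertiary halides by diorganozincs; what is new is the meeting of an unstabilised sp3 zinc nucleophile with a peroxycarbenium ion. No ring is closed: the six-membered oxane ring of the bicycle is opened, the 1,2-dioxolane ring is kept, and the freed arm is the masked acetate side chain. The new quaternary stereocentre C5 is controlled by C3 through the tether, because the leaving oxygen is held on the ring face that carries the C3 arm, so the alkyl group enters from the opposite face (inversion at the former bridgehead, either SN2-like on the silyloxonium ion or on the ion pair whose upper face is covered by the CH2CH2OSiMe3 arm and triflate) and ends trans to the arm and cis to the C3 methyl group, as in the target; the silyl cap also keeps zinc from being guided to the wrong face by the leaving oxygen. The step needs ionisation of C–O and not of C–OO (secured by the higher basicity of the ether oxygen and known for alkoxydioxolanes), alkyl transfer ahead of β-hydride transfer and ahead of capture of the cation by the diene of the chain (secured by the polarised C–Zn bond in a salt-free, non-coordinating medium at −78 °C, with the acid added last so that the cation is born in an excess of 15), and survival of the O–O bond (dialkylzincs should neither add to nor reduce a hindered dialkyl peroxide at this temperature).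

Step 11
Reactants: 18 2-[(3S,5S)-3,5-dimethyl-5-[(7E,9E,12Z)-pentadeca-7,9,12-trien-1-yl]-1,2-dioxolan-3-yl]ethan-1-ol
Product: 20 2-[(3R,5S)-3,5-dimethyl-5-[(7E,9E,12Z)-pentadeca-7,9,12-trien-1-yl]-1,2-dioxolan-3-yl]acetic acid, via aldehyde 19 (not isolated)
Conditions: TEMPO (0.2 equiv), PhI(OAc)2 (2.2 equiv), MeCN/H2O 1:1, 0 °C to rt
Reagents that add atoms: water, O
Why: Oxoammonium-catalysed oxidation takes the primary alcohol through the aldehyde hydrate to the acid without touching the dialkyl peroxide, the triene or the two fully substituted stereocentres.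

Step 12
Reactants: 20 2-[(3R,5S)-3,5-dimethyl-5-[(7E,9E,12Z)-pentadeca-7,9,12-trien-1-yl]-1,2-dioxolan-3-yl]acetic acid
Product: 21 methyl 2-[(3R,5S)-3,5-dimethyl-5-[(7E,9E,12Z)-pentadeca-7,9,12-trien-1-yl]-1,2-dioxolan-3-yl]acetate
Conditions: TMSCHN2 (1.2 equiv), toluene/MeOH 4:1, 0 °C
Reagents that add atoms: (trimethylsilyl)diazomethane, C[Si](C)(C)C=[N+]=[N-]
Why: Methyl esterification with (trimethylsilyl)diazomethane is neutral, so base-induced β-elimination of the peroxide from the ester is avoided.

**Compound list**
1 | pentane-2,4-dione | CC(=O)CC(C)=O | starting material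
2 | 1-(2-methyl-1,3-dioxolan-2-yl)propan-2-one | CC(=O)CC1(C)OCCO1 | intermediate
3 | 2-methyl-2-{[(2S)-2-methyloxiran-2-yl]methyl}-1,3-dioxolane | CC1(OCCO1)C[C@@]2(C)CO2 | intermediate
4 | 2-methyl-2-{[(2R)-2-methyloxetan-2-yl]methyl}-1,3-dioxolane | CC1(OCCO1)C[C@@]2(C)CCO2 | intermediate
5 | (3S)-3-hydroperoxy-3-methyl-4-(2-methyl-1,3-dioxolan-2-yl)butan-1-ol | CC1(OCCO1)C[C@](C)(CCO)OO | intermediate
6 | (1S,5S)-1,5-dimethyl-2,6,7-trioxabicyclo[3.2.1]octane | C[C@@]1(OC2)C[C@](C)(C2)OO1 | intermediate
7 | 1-bromo-6-chlorohexane | BrCCCCCCCl | starting material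
8 | 8-chlorooct-1-yne | C#CCCCCCCCl | intermediate
9 | (Z)-hex-3-en-1-ol | CC/C=C\CCO | starting material
10 | (Z)-hex-3-enal | CC/C=C\CC=O | intermediate
11 | (1E,4Z)-1-iodohepta-1,4-diene | CC/C=C\C/C=C/I | intermediate
12 | chlorobis(cyclopentadienyl)[(1E)-8-chlorooct-1-en-1-yl]zirconium | ClCCCCCC/C=C/[Zr](Cl)(C1C=CC=C1)C1C=CC=C1 | intermediate
13 | (3Z,6E,8E)-15-chloropentadeca-3,6,8-triene | CC/C=C\C/C=C/C=C/CCCCCCCl | intermediate
14 | (3Z,6E,8E)-15-iodopentadeca-3,6,8-triene | CC/C=C\C/C=C/C=C/CCCCCCI | intermediate
15 | bis[(7E,9E,12Z)-pentadeca-7,9,12-trien-1-yl]zinc | CC/C=C\C/C=C/C=C/CCCCCC[Zn]CCCCCC/C=C/C=C/C/C=C\CC | intermediate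
16 | (3S)-3,5-dimethyl-3-[2-(trimethylsilyloxy)ethyl]-3,4-dihydro-1,2-dioxol-1-ium triflate (peroxycarbenium ion pair) | CC1=[O+]O[C@@](C)(CCO[Si](C)(C)C)C1.[O-]S(=O)(=O)C(F)(F)F | intermediate
17 | {2-[(3S,5S)-3,5-dimethyl-5-[(7E,9E,12Z)-pentadeca-7,9,12-trien-1-yl]-1,2-dioxolan-3-yl]ethoxy}trimethylsilane | CC/C=C\C/C=C/C=C/CCCCCC[C@@]1(C)C[C@](C)(CCO[Si](C)(C)C)OO1 | intermediate
18 | 2-[(3S,5S)-3,5-dimethyl-5-[(7E,9E,12Z)-pentadeca-7,9,12-trien-1-yl]-1,2-dioxolan-3-yl]ethan-1-ol | CC/C=C\C/C=C/C=C/CCCCCC[C@@]1(C)C[C@](C)(CCO)OO1 | intermediate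
19 | 2-[(3R,5S)-3,5-dimethyl-5-[(7E,9E,12Z)-pentadeca-7,9,12-trien-1-yl]-1,2-dioxolan-3-yl]acetaldehyde | CC/C=C\C/C=C/C=C/CCCCCC[C@@]1(C)C[C@](C)(CC=O)OO1 | intermediate
20 | 2-[(3R,5S)-3,5-dimethyl-5-[(7E,9E,12Z)-pentadeca-7,9,12-trien-1-yl]-1,2-dioxolan-3-yl]acetic acid | CC/C=C\C/C=C/C=C/CCCCCC[C@@]1(C)C[C@](C)(CC(=O)O)OO1 | intermediate
21 | methyl 2-[(3R,5S)-3,5-dimethyl-5-[(7E,9E,12Z)-pentadeca-7,9,12-trien-1-yl]-1,2-dioxolan-3-yl]acetate | CC/C=C\C/C=C/C=C/CCCCCC[C@@]1(C)C[C@](C)(CC(=O)OC)OO1 | target

**Count**
Total steps: 12. Longest linear sequence: 8 steps (5, 6, 7, 8, 9, 10, 11, 12).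

**Steps most likely to fail**

1. Step 10.
- What may go wrong: the zinc alkyl may pass a β-hydride instead of the alkyl group. The cation may be captured by the diene of a second chain. Ionisation may run the other way, with loss of the peroxide oxygen. The facial bias may fade if a free ion is formed.
- Fallback (known chemistry): it sets out from 11 and 6 and comes back at 18. It replaces the sp3 nucleophile by a silyl enol ether whose carbonyl group acts as a removable activating group.
- Commercial oct-7-yn-2-one is hydroborated with pinacolborane (Cy2BH cat., neat, rt) to (E)-8-(4,4,5,5-tetramethyl-1,3,2-dioxaborolan-2-yl)oct-7-en-2-one F1.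
- Suzuki–Miyaura coupling of F1 with 11 (Pd(PPh3)4, aq K3PO4, THF) gives (7E,9E,12Z)-pentadeca-7,9,12-trien-2-one F2.
- Kinetic silylation (LiN(i-Pr)2, TMSCl, THF, −78 °C) gives trimethyl{[(7E,9E,12Z)-pentadeca-1,7,9,12-tetraen-2-yl]oxy}silane F3.
- F3 displaces the bridging oxygen of 6 under TMSOTf catalysis in CH2Cl2 at −78 °C. This is the Mukaiyama-type displacement known for alkoxydioxolanes, with the same tether-controlled facial course. After work-up it gives (7E,9E,12Z)-1-[(3R,5S)-5-(2-hydroxyethyl)-3,5-dimethyl-1,2-dioxolan-3-yl]pentadeca-7,9,12-trien-2-one F4.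
- Condensation with TsNHNH2 gives the tosylhydrazone F5. Reduction with catecholborane followed by NaOAc·3H2O removes the carbonyl group and gives 18.

2. Step 3.
- What may go wrong: the tertiary C–O bond of the oxetane may ionise before hydrogen peroxide arrives. This would cause partial loss of configuration at the future C3, and all later compounds would then be scalemic.
- Fallback: it sets out from 20 and comes back at 21. It replaces stereospecific substitution as the only source of optical purity by an auxiliary-based separation.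
- Acid 20 is coupled with (S)-4-benzyloxazolidin-2-one (PivCl, Et3N, LiCl, THF). This gives (4S)-4-benzyl-3-{[(3R,5S)-3,5-dimethyl-5-[(7E,9E,12Z)-pentadeca-7,9,12-trien-1-yl]-1,2-dioxolan-3-yl]acetyl}-1,3-oxazolidin-2-one F6 together with its (3S,5R) diastereomer F7.
- The two are separated by chromatography. Methanolysis of F6 (MeOMgBr, MeOH/CH2Cl2, 0 °C) gives 21 directly, so step 12 is not needed.

3. Step 2.
- What may go wrong: the catalyst may discriminate poorly between methyl and the ketal-bearing CH2 group, or the second, catalyst-assisted methylene transfer may stall.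
- Fallback: it sets out from 2 and comes back at 4. It replaces asymmetric catalysis on the ketone by kinetic resolution of the epoxide.
- Racemic Corey–Chaykovsky epoxidation (Me3SI, NaH, DMSO/THF, 0 °C) gives racemic 2-methyl-2-[(2-methyloxiran-2-yl)methyl]-1,3-dioxolane F8.
- Chromium-salen-catalysed azidolysis follows, with [N,N'-bis(3,5-di-tert-butylsalicylidene)cyclohexane-1,2-diaminato]CrN3 in the enantiomer that consumes the (R)-epoxide, TMSN3 (0.55 equiv) and i-PrOH. It converts the unwanted enantiomer into (2R)-1-azido-2-methyl-3-(2-methyl-1,3-dioxolan-2-yl)propan-2-ol F9 and leaves 3, which is now isolated.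
- Ring expansion of 3 with achiral dimethylsulfoxonium methylide (Me3S(O)I, KOt-Bu, t-BuOH, 50 °C) gives 4.

**Further compounds**
F1 | step 10 | (E)-8-(4,4,5,5-tetramethyl-1,3,2-dioxaborolan-2-yl)oct-7-en-2-one | CC(=O)CCCC/C=C/B1OC(C)(C)C(C)(C)O1
F2 | step 10 | (7E,9E,12Z)-pentadeca-7,9,12-trien-2-one | CC/C=C\C/C=C/C=C/CCCCC(C)=O
F3 | step 10 | trimethyl{[(7E,9E,12Z)-pentadeca-1,7,9,12-tetraen-2-yl]oxy}silane | CC/C=C\C/C=C/C=C/CCCCC(=C)O[Si](C)(C)C
F4 | step 10 | (7E,9E,12Z)-1-[(3R,5S)-5-(2-hydroxyethyl)-3,5-dimethyl-1,2-dioxolan-3-yl]pentadeca-7,9,12-trien-2-one | CC/C=C\C/C=C/C=C/CCCCC(=O)C[C@@]1(C)C[C@](C)(CCO)OO1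
F5 | step 10 | tosylhydrazone of F4 | CC/C=C\C/C=C/C=C/CCCCC(=NNS(=O)(=O)c1ccc(C)cc1)C[C@@]2(C)C[C@](C)(CCO)OO2
F6 | step 3 | (4S)-4-benzyl-3-{[(3R,5S)-3,5-dimethyl-5-[(7E,9E,12Z)-pentadeca-7,9,12-trien-1-yl]-1,2-dioxolan-3-yl]acetyl}-1,3-oxazolidin-2-one | CC/C=C\C/C=C/C=C/CCCCCC[C@@]1(C)C[C@](C)(CC(=O)N2[C@@H](Cc3ccccc3)COC2=O)OO1
F7 | step 3 | (4S)-4-benzyl-3-{[(3S,5R)-3,5-dimethyl-5-[(7E,9E,12Z)-pentadeca-7,9,12-trien-1-yl]-1,2-dioxolan-3-yl]acetyl}-1,3-oxazolidin-2-one | CC/C=C\C/C=C/C=C/CCCCCC[C@]1(C)C[C@@](C)(CC(=O)N2[C@@H](Cc3ccccc3)COC2=O)OO1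
F8 | step 2 | racemic 2-methyl-2-[(2-methyloxiran-2-yl)methyl]-1,3-dioxolane | CC1(OCCO1)CC2(C)CO2
F9 | step 2 | (2R)-1-azido-2-methyl-3-(2-methyl-1,3-dioxolan-2-yl)propan-2-ol | CC1(OCCO1)C[C@](O)(C)CN=[N+]=[N-]
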